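**Plan**

1. Retrosynthesis (isochromenone numbering: C1 carbonyl, O2, C3, C4, C4a, C5–C8, C8a): the lactone C1–O2 bond is opened to a 6-(2-silyloxyalkyl)salicylate, and the benzene ring is then cut at C8–C8a and C4a–C5 to an acyclic silyloxy dienynoate plus 1-methoxycyclohexa-1,3-diene.
2. Enabling feature: the benzene ring (C4a, C5–C8, C8a) carries the C8 oxygen, the C1 carboxyl (on C8a) and the C4 methylene (on C4a) on three adjacent carbons. An alk-2-ynoate (C1–C8a≡C4a–C4) and a 1-oxygenated cyclohexa-1,3-diene deliver exactly this pattern.
3. The ynoate is cut at C1–C8a (acetylide carboxylation), at C3–C4 (propargylation of a dienal) and at the C3′=C4′ alkene of the side chain (vinylogous Horner–Wadsworth–Emmons reaction on tetradecanal).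
4. Forward: the chain is assembled first (steps 1–6), the benzene ring is built by [4+2]/retro-[4+2] (step 7), the phenol is unmasked (step 8), and the lactone ring closes last (step 9).
5. Stereochemistry: C3 (R) comes from a catalyst-controlled propargylboration of the dienal. Both E alkenes come from the E-phosphonate and the E-selective olefination, and no later step touches them.

Key step: step 7

Assumption: the (R)-configured phosphoric acid is taken to direct the allenylboronate to the re face of the dienal, as expected for aryl and alkenyl aldehydes; should Mosher ester analysis of 8 show the opposite sense, the (S)-catalyst would be used.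

Remark on the endgame: the methyl ether is cleaved before the lactone is formed, because a boron-chelated dienylic lactone would be more prone to C3–O ionization than the silyl ether is.

**Route**

Step 1
Reactants: 1 tetradecanal; 2 triethyl 4-phosphonocrotonate
Product: 3 ethyl (2E,4E)-octadeca-2,4-dienoate
Conditions: 2, LiN(SiMe3)2, THF, −78 °C; then 1, −78 °C to 0 °C
Reagents that add atoms: none
Why: Vinylogous Horner–Wadsworth–Emmons olefination; the stabilized anion reacts at its phosphorus-bearing carbon and the new C4=C5 bond is expected to form E-selectively while the 2E bond of the reagent is carried over, any 4Z isomer being removable by chromatography.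

Step 2
Reactants: 3 ethyl (2E,4E)-octadeca-2,4-dienoate
Product: 4 (2E,4E)-octadeca-2,4-dien-1-ol
Conditions: i-Bu2AlH (2.2 equiv), CH2Cl2, −78 °C to 0 °C; aq. potassium sodium tartrate
Reagents that add atoms: none
Why: Aluminium hydride 1,2-reduction of a conjugated ester to the allylic alcohol, which leaves the diene untouched.

Step 3
Reactants: 4 (2E,4E)-octadeca-2,4-dien-1-ol
Product: 5 (2E,4E)-octadeca-2,4-dienal
Conditions: MnO2 (activated, excess), CH2Cl2, rt
Reagents that add atoms: none
Why: Chemoselective allylic oxidation on MnO2, which stops at the aldehyde under neutral conditions and should not scramble alkene geometry.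

Step 4
Reactants: 5 (2E,4E)-octadeca-2,4-dienal; 6 allenylboronic acid pinacol ester
Product: 8 (4R,5E,7E)-henicosa-5,7-dien-1-yn-4-ol, via pinacol borate ester 7 (not isolated)
Conditions: (R)-TRIP phosphoric acid [(R)-3,3′-bis(2,4,6-triisopropylphenyl)-1,1′-binaphthyl-2,2′-diyl hydrogen phosphate] (10 mol%), 4 Å MS, PhMe, −20 °C; aq. NaHCO3 work-up
Reagents that add atoms: none
Why: Chiral Brønsted acid-catalysed propargylboration; the allenyl γ-carbon adds 1,2 to the aldehyde through a closed six-membered transition state (SE2′) organized by hydrogen bonding of the phosphoric acid to the boronate oxygen and the formyl C–H, and the 3,3′-aryl groups of the catalyst expose the re face, which sets C4 as R.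

Step 5
Reactants: 8 (4R,5E,7E)-henicosa-5,7-dien-1-yn-4-ol
Product: 9 tert-butyl{[(4R,5E,7E)-henicosa-5,7-dien-1-yn-4-yl]oxy}dimethylsilane
Conditions: TBSCl, imidazole, DMF, 0 °C to rt
Reagents that add atoms: tert-butyldimethylsilyl chloride, CC(C)(C)[Si](C)(C)Cl
Why: Imidazole-promoted O-silylation of a secondary alcohol; the C–O bond at the stereocentre is not broken.

Step 6
Reactants: 9 tert-butyl{[(4R,5E,7E)-henicosa-5,7-dien-1-yn-4-yl]oxy}dimethylsilane
Product: 11 methyl (5R,6E,8E)-5-(tert-butyldimethylsilyloxy)docosa-6,8-dien-2-ynoate, via lithium acetylide 10 (not isolated)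
Conditions: n-BuLi (1.05 equiv), THF, −78 °C; then ClCO2Me, −78 °C to −20 °C
Reagents that add atoms: methyl chloroformate, COC(=O)Cl
Why: Deprotonation of the terminal alkyne and C-acylation of the acetylide with a chloroformate; keeping the mixture cold and free of excess base avoids γ-deprotonation of the ynoate and β-elimination of the silyloxy group.

Step 7
Reactants: 11 methyl (5R,6E,8E)-5-(tert-butyldimethylsilyloxy)docosa-6,8-dien-2-ynoate; 12 1-methoxycyclohexa-1,3-diene
Product: 14 methyl 2-[(2R,3E,5E)-2-(tert-butyldimethylsilyloxy)nonadeca-3,5-dienyl]-6-methoxybenzoate, via bicyclo[2.2.2]octadiene adduct 13 (not isolated)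
Conditions: 12 (5 equiv), BHT (cat.), PhMe, base-washed sealed tube, 110 °C, then 180 °C
Reagents that add atoms: none
Why: Alder–Rickert reaction: a normal-demand [4+2] cycloaddition joins the unsubstituted diene terminus of 12 to the ynoate β-carbon and the methoxy-bearing terminus to the α-carbon (the C4a–C5 and C8–C8a bonds of the target), giving bicyclo[2.2.2]octa-2,5-diene 13, which at the higher temperature loses its saturated two-carbon bridge as ethylene by an irreversible retro-[4+2] reaction driven by aromatization. The closest known reaction type is the thermal benzannulation of 1-methoxycyclohexa-1,3-diene with alk-2-ynoates to 6-substituted 2-methoxybenzoates. The benzene ring, the only ring formed, closes by intermolecular cycloaddition (both σ-bonds in one concerted step, no tether) followed by cycloreversion. No stereocentre is created in 14, because the two bridgehead centres of 13 are erased on aromatization, and the silyloxy-bearing carbon takes no part under these neutral conditions and should stay R. The required regioselectivity (methoxy ortho to the ester) follows from matching the largest HOMO coefficient at the diene carbon remote from oxygen with the largest LUMO coefficient at the ynoate β-carbon. The required chemoselectivity over the acyclic (E,E)-diene follows from the locked s-cis geometry, higher HOMO and excess of 12, and the two-atom spacing between the side-chain diene and the alkyne rules out an intramolecular cycloaddition.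

Step 8
Reactants: 14 methyl 2-[(2R,3E,5E)-2-(tert-butyldimethylsilyloxy)nonadeca-3,5-dienyl]-6-methoxybenzoate
Product: 16 methyl 2-[(2R,3E,5E)-2-(tert-butyldimethylsilyloxy)nonadeca-3,5-dienyl]-6-hydroxybenzoate, via dichloroboryl aryl ether 15 (not isolated)
Conditions: BCl3 (1.2 equiv), CH2Cl2, −78 °C; aq. NaHCO3
Reagents that add atoms: none
Why: Chelation-directed aryl methyl ether cleavage; BCl3 binds between the ester carbonyl and the ortho methoxy oxygen, chloride removes the activated O-methyl group by SN2, and the boron chelate is hydrolysed on quench, while near-stoichiometric reagent at low temperature should spare the hindered, weakly basic silyl ether, the methyl ester and the diene.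

Step 9
Reactants: 16 methyl 2-[(2R,3E,5E)-2-(tert-butyldimethylsilyloxy)nonadeca-3,5-dienyl]-6-hydroxybenzoate
Product: 18 (3R)-3-[(1E,3E)-heptadeca-1,3-dienyl]-8-hydroxy-3,4-dihydro-1H-isochromen-1-one, via hydroxy ester 17 (not isolated)
Conditions: Bu4NF (3 equiv), THF, 0 °C to 45 °C; aq. NH4Cl
Reagents that add atoms: none
Why: Fluoride cleaves the Si–O bond and the liberated secondary oxygen attacks the ortho ester carbonyl in a 6-exo-trig acyl substitution that expels methoxide and closes the δ-lactone; the carbinol C–O bond is never broken, so the R configuration is retained.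

**Compound list**

1 | tetradecanal | CCCCCCCCCCCCCC=O | starting material
2 | triethyl 4-phosphonocrotonate [ethyl (2E)-4-(diethoxyphosphoryl)but-2-enoate] | CCOC(=O)/C=C/CP(=O)(OCC)OCC | starting material
3 | ethyl (2E,4E)-octadeca-2,4-dienoate | CCCCCCCCCCCCC/C=C/C=C/C(=O)OCC | intermediate
4 | (2E,4E)-octadeca-2,4-dien-1-ol | CCCCCCCCCCCCC/C=C/C=C/CO | intermediate
5 | (2E,4E)-octadeca-2,4-dienal | CCCCCCCCCCCCC/C=C/C=C/C=O | intermediate
6 | allenylboronic acid pinacol ester | C=C=CB1OC(C)(C)C(C)(C)O1 | starting material
7 | 2-{[(4R,5E,7E)-henicosa-5,7-dien-1-yn-4-yl]oxy}-4,4,5,5-tetramethyl-1,3,2-dioxaborolane | CCCCCCCCCCCCC/C=C/C=C/[C@H](OB1OC(C)(C)C(C)(C)O1)CC#C | intermediate (not isolated)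
8 | (4R,5E,7E)-henicosa-5,7-dien-1-yn-4-ol | CCCCCCCCCCCCC/C=C/C=C/[C@H](O)CC#C | intermediate
9 | tert-butyl{[(4R,5E,7E)-henicosa-5,7-dien-1-yn-4-yl]oxy}dimethylsilane | CCCCCCCCCCCCC/C=C/C=C/[C@H](O[Si](C)(C)C(C)(C)C)CC#C | intermediate
10 | lithium acetylide of 9 | CCCCCCCCCCCCC/C=C/C=C/[C@H](O[Si](C)(C)C(C)(C)C)CC#C[Li] | intermediate (not isolated)
11 | methyl (5R,6E,8E)-5-(tert-butyldimethylsilyloxy)docosa-6,8-dien-2-ynoate | CCCCCCCCCCCCC/C=C/C=C/[C@H](O[Si](C)(C)C(C)(C)C)CC#CC(=O)OC | intermediate
12 | 1-methoxycyclohexa-1,3-diene | COC1=CC=CCC1 | starting material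
13 | methyl 3-[(2R,3E,5E)-2-(tert-butyldimethylsilyloxy)nonadeca-3,5-dienyl]-1-methoxybicyclo[2.2.2]octa-2,5-diene-2-carboxylate (both bridgehead diastereomers) | CCCCCCCCCCCCC/C=C/C=C/[C@H](O[Si](C)(C)C(C)(C)C)CC1=C(C(=O)OC)C2(OC)CCC1C=C2 | intermediate (not isolated)
14 | methyl 2-[(2R,3E,5E)-2-(tert-butyldimethylsilyloxy)nonadeca-3,5-dienyl]-6-methoxybenzoate | CCCCCCCCCCCCC/C=C/C=C/[C@H](O[Si](C)(C)C(C)(C)C)Cc1cccc(OC)c1C(=O)OC | intermediate
15 | methyl 2-[(2R,3E,5E)-2-(tert-butyldimethylsilyloxy)nonadeca-3,5-dienyl]-6-(dichloroboryloxy)benzoate (boron chelated by the ester carbonyl) | CCCCCCCCCCCCC/C=C/C=C/[C@H](O[Si](C)(C)C(C)(C)C)Cc1cccc(OB(Cl)Cl)c1C(=O)OC | intermediate (not isolated)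
16 | methyl 2-[(2R,3E,5E)-2-(tert-butyldimethylsilyloxy)nonadeca-3,5-dienyl]-6-hydroxybenzoate | CCCCCCCCCCCCC/C=C/C=C/[C@H](O[Si](C)(C)C(C)(C)C)Cc1cccc(O)c1C(=O)OC | intermediate
17 | methyl 2-hydroxy-6-[(2R,3E,5E)-2-hydroxynonadeca-3,5-dienyl]benzoate | CCCCCCCCCCCCC/C=C/C=C/[C@H](O)Cc1cccc(O)c1C(=O)OC | intermediate (not isolated)
18 | (3R)-3-[(1E,3E)-heptadeca-1,3-dienyl]-8-hydroxy-3,4-dihydro-1H-isochromen-1-one | CCCCCCCCCCCCC/C=C/C=C/[C@H]1Cc2cccc(O)c2C(=O)O1 | target

**Step count and risks**

Total steps: 9. Longest linear sequence: 9 steps (1 to 18).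

Steps most likely to fail:

Step 7. The ethylene extrusion needs prolonged heating near 180 °C. During this the dienylic silyl ether may degrade, the side-chain diene may be drawn into cycloaddition or oligomerization, and diene 12 may isomerize by [1,5]-hydrogen shift to its 2-methoxy isomer before it reacts, which would erode the regiochemistry. Fallback, setting out from 11 and coming back at 16: the same two ring bonds are made by a [4+2] cycloaddition whose adduct aromatizes by elimination at much lower temperature instead of by cycloreversion. Methyl crotonate is converted with LiN(i-Pr)2 and Me3SiCl (THF, −78 °C) into (1-methoxybuta-1,3-dienyloxy)trimethylsilane F1. Heating 11 with excess F1 in toluene at 80–100 °C should give, with the same polarity matching, methyl 2-[(2R,3E,5E)-2-(tert-butyldimethylsilyloxy)nonadeca-3,5-dienyl]-6-methoxy-6-(trimethylsilyloxy)cyclohexa-1,4-diene-1-carboxylate F2. On work-up with dilute aqueous citric acid the mixed ketal of F2 should collapse with loss of methanol and trimethylsilanol, and the resulting dienone tautomerizes to phenol 16. This bypasses 14 and step 8.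

Step 8. BCl3 may coordinate competitively to the silyl ether oxygen, leading to loss of the silyl group or ionization of the dienylic C–O bond with racemization or elimination; demethylation may also stall at low temperature because an ester is a weaker chelating partner than a ketone. Fallback, setting out from 14 and coming back at 18: both O-methyl groups are removed by SN2 attack of a soft nucleophile instead of by a Lewis acid. NaSEt in DMF at about 110 °C should dealkylate the hindered methyl ester and the aryl methyl ether, giving after buffered acidification (aq. NaH2PO4) 2-[(2R,3E,5E)-2-(tert-butyldimethylsilyloxy)nonadeca-3,5-dienyl]-6-hydroxybenzoic acid F3. Bu4NF in THF then frees 2-hydroxy-6-[(2R,3E,5E)-2-hydroxynonadeca-3,5-dienyl]benzoic acid F4. Carbodiimide activation of the carboxyl group (EDC·HCl, cat. DMAP, CH2Cl2, 0 °C) closes the lactone with retention, since the carbinol C–O bond is not broken, to give 18.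

Step 4. Facial discrimination may be insufficient for a long-chain dienal, or turnover may be slow at the temperature needed for selectivity. Fallback, setting out from 5 and coming back at 8: racemic addition followed by enzymatic kinetic resolution. Zinc dust and propargyl bromide in THF/aq. NH4Cl (Barbier conditions) convert 5 into racemic (5E,7E)-henicosa-5,7-dien-1-yn-4-ol F5. A lipase (Pseudomonas cepacia lipase or Candida antarctica lipase B) with vinyl acetate in hexane should acylate the (R)-enantiomer preferentially, in line with the usual preference of lipases for secondary alcohols with one large (dienyl) and one medium (propargyl) substituent. This gives (4R,5E,7E)-henicosa-5,7-dien-1-yn-4-yl acetate F6, which is separated from the unreacted (S)-alcohol and methanolysed (K2CO3, MeOH, 0 °C) to 8.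

**Further compounds**

F1 | step 7 | (1-methoxybuta-1,3-dienyloxy)trimethylsilane (E/Z mixture at the ketene acetal) | COC(O[Si](C)(C)C)=CC=C
F2 | step 7 | methyl 2-[(2R,3E,5E)-2-(tert-butyldimethylsilyloxy)nonadeca-3,5-dienyl]-6-methoxy-6-(trimethylsilyloxy)cyclohexa-1,4-diene-1-carboxylate (both ketal epimers) | CCCCCCCCCCCCC/C=C/C=C/[C@H](O[Si](C)(C)C(C)(C)C)CC1=C(C(=O)OC)C(OC)(O[Si](C)(C)C)C=CC1
F3 | step 8 | 2-[(2R,3E,5E)-2-(tert-butyldimethylsilyloxy)nonadeca-3,5-dienyl]-6-hydroxybenzoic acid | CCCCCCCCCCCCC/C=C/C=C/[C@H](O[Si](C)(C)C(C)(C)C)Cc1cccc(O)c1C(=O)O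
F4 | step 8 | 2-hydroxy-6-[(2R,3E,5E)-2-hydroxynonadeca-3,5-dienyl]benzoic acid | CCCCCCCCCCCCC/C=C/C=C/[C@H](O)Cc1cccc(O)c1C(=O)O
F5 | step 4 | racemic (5E,7E)-henicosa-5,7-dien-1-yn-4-ol | CCCCCCCCCCCCC/C=C/C=C/C(O)CC#C
F6 | step 4 | (4R,5E,7E)-henicosa-5,7-dien-1-yn-4-yl acetate | CCCCCCCCCCCCC/C=C/C=C/[C@H](OC(C)=O)CC#C
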